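The bicyclo[3.3.1]nonene is cut at C5–C6 and C1–C8. This removes C6–C7–C8 of ring B as an enal and leaves ring A as a cyclohexanone. The feature exploited is that both bridgeheads, C1 (methyl-bearing) and C5 (formyl-bearing), flank the oxygenated bridge carbon C9, so a single ketone there provides two nucleophilic sites in turn. In one operation a chiral secondary amine steers conjugate addition of C5 to the enal. An aldol from C1 then bridges ring A, closing ring B and setting C6, C5 and C1. The precursors are a racemic 4-methyl-3-oxocyclohexane-1,2-dicarboxylate, assembled by a Diels–Alder reaction, and an (R)-citronellal-derived γ-branched (E)-enal that already carries C1′.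

Key step: step 9

Numbering: the atom labels of the target are used for all bicyclic intermediates and for the CIP descriptors in their names.
- C1 is the methyl-bearing bridgehead, followed by C2 and C3.
- C4 carries C11, and the bridgehead C5 carries C12.
- C6 carries the side chain through C1′, followed by C7 and C8; C9 is the one-carbon bridge.
- Ring A = C1–C2–C3–C4–C5–C9 and ring B = C1–C8–C7–C6–C5–C9.

Assumption: the ring A keto diester is used as the racemic diastereomer mixture. Its C1 and C5 centres equilibrate by enolisation. C4 does not equilibrate under the key-step conditions, so the bicyclic intermediates are carried as C4 epimer mixtures until C4 becomes trigonal.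

Assumption: (R)-citronellal of high enantiomeric purity is used, and its stereocentre becomes C1′ unchanged.

Step 1
Reactants: 1 tiglic aldehyde [(E)-2-methylbut-2-enal]
Product: 2 (1E)-2-methyl-1-(trimethylsilyloxy)buta-1,3-diene
Conditions: Me3SiOTf, Et3N, Et2O, 0 °C
Reagents that add atoms: trimethylsilyl trifluoromethanesulfonate, C[Si](C)(C)OS(=O)(=O)C(F)(F)F
Why: Soft enolisation (O-silylation, then γ-deprotonation by the amine) of the s-trans enal should give the silyl dienol ether as the (1E) isomer, whose s-cis conformer is unhindered for cycloaddition.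

Step 2
Reactants: 2 (1E)-2-methyl-1-(trimethylsilyloxy)buta-1,3-diene; 3 dimethyl fumarate
Product: 5 dimethyl 3-hydroxy-4-methylcyclohex-4-ene-1,2-dicarboxylate (racemic diastereomer mixture), via silyl ether cycloadduct 4 (not isolated)
Conditions: toluene, 110 °C; then 1 M HCl, THF, 0 °C
Reagents that add atoms: none
Why: This is a normal-electron-demand Diels–Alder reaction of a 1-oxygenated diene with a symmetrical dienophile, so no regiochemical question arises, the oxygen ends up next to an ester-bearing carbon, and the relative configuration is irrelevant because every centre formed is later trigonal or enolisable.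

Step 3
Reactants: 5 dimethyl 3-hydroxy-4-methylcyclohex-4-ene-1,2-dicarboxylate
Product: 6 dimethyl 3-hydroxy-4-methylcyclohexane-1,2-dicarboxylate (racemic diastereomer mixture)
Conditions: H2 (1 atm), 5% Pt/C, EtOAc, rt
Reagents that add atoms: none
Why: Heterogeneous catalytic hydrogenation of the only alkene is placed before the alcohol oxidation so that a 2-methylcyclohexenone β-keto ester, whose dienol aromatises easily, is never formed, and platinum is preferred to palladium to limit allylic C–O hydrogenolysis.

Step 4
Reactants: 6 dimethyl 3-hydroxy-4-methylcyclohexane-1,2-dicarboxylate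
Product: 7 dimethyl 4-methyl-3-oxocyclohexane-1,2-dicarboxylate (racemic diastereomer and keto–enol mixture)
Conditions: DMP (1.1 equiv), CH2Cl2, 0 °C → rt
Reagents that add atoms: none
Why: Dess–Martin oxidation converts the β-hydroxy ester into the β-keto ester under neutral conditions, and limiting the oxidant avoids α-hydroxylation of the enolised product.

Step 5
Reactants: 8 (R)-citronellal
Product: 10 (3R)-2-(anilinooxy)-3,7-dimethyloct-6-en-1-ol (C2 epimers immaterial), via α-anilinooxy aldehyde 9 (not isolated)
Conditions: PhNO, L-proline (20 mol%), MeCN, −20 °C; then NaBH4, MeOH, 0 °C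
Reagents that add atoms: nitrosobenzene, O=Nc1ccccc1
Why: Proline-catalysed α-aminoxylation (enamine catalysis, O-selective nitroso aldol reaction) oxygenates only the aldehyde α-carbon and spares the trisubstituted alkene that peracid- or osmium-based oxidants would attack, while C3 is not involved and the new C2 centre is destroyed in step 7.

Step 6
Reactants: 10 (3R)-2-(anilinooxy)-3,7-dimethyloct-6-en-1-ol
Product: 11 (3R)-3,7-dimethyloct-6-ene-1,2-diol
Conditions: Zn, AcOH, EtOH, rt
Reagents that add atoms: none
Why: Dissolving-metal reductive cleavage breaks the weak N–O bond and frees the 1,2-diol without touching the isolated alkene, which catalytic hydrogenolysis would saturate.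

Step 7
Reactants: 11 (3R)-3,7-dimethyloct-6-ene-1,2-diol
Product: 12 (2R)-2,6-dimethylhept-5-enal
Conditions: NaIO4, THF/pH 7 buffer, 0 °C → rt
Reagents that add atoms: none
Why: Periodate glycol cleavage (Malaprade reaction) excises the former aldehyde carbon as formaldehyde under neutral conditions that neither touch the alkene nor epimerise the α-stereocentre, which is the unchanged citronellal centre.

Step 8
Reactants: 12 (2R)-2,6-dimethylhept-5-enal; 13 (triphenylphosphoranylidene)acetaldehyde
Product: 14 (2E,4R)-4,8-dimethylnona-2,7-dienal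
Conditions: toluene, 80 °C
Reagents that add atoms: none
Why: The Wittig reaction with a stabilised ylide adds C7 and C8 directly at the aldehyde oxidation level with E selectivity, the salt-free non-basic medium preserves the adjacent stereocentre, and the product enal is less electrophilic than 12, which limits a second homologation.

Step 9
Reactants: 7 dimethyl 4-methyl-3-oxocyclohexane-1,2-dicarboxylate; 14 (2E,4R)-4,8-dimethylnona-2,7-dienal
Product: 16 dimethyl (1S,5R,6S)-8-hydroxy-1-methyl-6-[(2R)-6-methylhept-5-en-2-yl]-9-oxobicyclo[3.3.1]nonane-4,5-dicarboxylate (C4/C8 epimer mixture), via keto aldehyde Michael adduct 15 (not isolated)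
Conditions: (S)-2-[diphenyl(trimethylsilyloxy)methyl]pyrrolidine (20 mol%), PhCO2H (20 mol%), 7 (2 equiv), toluene, 0 °C, slow addition of 14; then DBU (1.5 equiv), 0 °C → rt
Reagents that add atoms: none
Why: The (S)-amine and 14 form an E-configured, s-trans iminium ion with one face covered by the CPh2(OSiMe3) group, the enol of 7 bonds through C5 to C6 on the open face, hydrolysis of the resulting enamine frees keto aldehyde 15 and returns the catalyst, and DBU then enolises C1 for addition to the C8 aldehyde. The closest known reaction type is the diarylprolinol silyl ether catalysed domino Michael–aldol [3+3] annulation of cyclic β-keto esters with enals to hydroxy-9-oxobicyclo[3.3.1]nonanes, and base-induced aldol closure onto a fully substituted bridgehead carbon is known from bicyclo[3.3.1]nonanone core syntheses, so only the combination on this hindered pair is untried. Ring B closes by a 6-(enolendo)-exo-trig aldol through a chair in which the C5–C6 and C1–C8 bonds are both axial on ring A. C6 (S) is set by the catalyst, which has to outweigh only a weak bias from C1′ because that centre tells merely methyl from a primary alkyl chain; C5 (R) should come from attack anti to the pseudoaxial C4 ester in the better matched enantiomer of racemic 7 (hence two equivalents) and is backed by the reversibility of both bond formations, which should drain material into the chair–chair bicycle with the side chain equatorial on ring B; C1 has no choice, since the three-carbon bridge can span only one face of ring A; C8 is uncontrolled and is deleted in step 11. Site selectivity is built into 7: C5 is its only doubly activated carbon, C1 is the only enolisable ketone position once C5 is quaternary, and the C9 ketone of 16 has no α-hydrogen, so dehydration or further aldol chemistry cannot follow. The γ-hydrogen at C1′ could be lost through iminium–dienamine equilibration, which is countered by adding 14 slowly to a concentrated excess of the strongly enolised donor at 0 °C with nothing more basic than benzoate present, and DBU is added only after 14 is consumed so that no uncatalysed conjugate addition can occur.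

Step 10
Reactants: 16 bicyclic aldol (8-hydroxy-9-oxo diester)
Product: 17 dimethyl (1S,5R,6S)-1-methyl-6-[(2R)-6-methylhept-5-en-2-yl]-9-oxo-8-(phenoxycarbonothioyloxy)bicyclo[3.3.1]nonane-4,5-dicarboxylate (C4/C8 epimer mixture)
Conditions: PhOC(S)Cl, DMAP, MeCN, rt
Reagents that add atoms: O-phenyl chlorothionoformate, S=C(Cl)Oc1ccccc1
Why: Thioacylation of the C8 hydroxyl under weakly basic conditions (first stage of the Barton–McCombie deoxygenation) avoids the alkoxide that xanthate formation with NaH, CS2 and MeI would need and that would trigger retro-aldol opening of the β-hydroxy ketone, and elimination toward quaternary C1 is impossible.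

Step 11
Reactants: 17 C8 phenyl thionocarbonate
Product: 18 dimethyl (1R,5R,6S)-1-methyl-6-[(2R)-6-methylhept-5-en-2-yl]-9-oxobicyclo[3.3.1]nonane-4,5-dicarboxylate (C4 epimer mixture)
Conditions: n-Bu3SnH (0.5 M), AIBN, toluene, 90 °C
Reagents that add atoms: none
Why: In the Barton–McCombie deoxygenation the stannyl radical adds to C=S, β-scission gives the secondary C8 radical and hydrogen transfer completes the reduction, and a high stannane concentration lets hydrogen abstraction outrun a 1,2-acyl shift through C9 or a seven-membered closure onto the remote side-chain alkene.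

Step 12
Reactants: 18 9-oxo diester
Product: 21 dimethyl (1R,5R,6S)-1-methyl-6-[(2R)-6-methylhept-5-en-2-yl]-9-oxobicyclo[3.3.1]non-3-ene-4,5-dicarboxylate, via C4 phenylselenide 19 (not isolated), via C4 selenoxide 20 (not isolated)
Conditions: KN(SiMe3)2, THF, −78 °C; PhSeBr (1.0 equiv), −78 °C; then NaIO4, THF/MeOH/H2O, 0 °C → rt
Reagents that add atoms: none
Why: Ester enolate selenenylation and selenoxide syn-elimination should work because C4–H is the only acidic hydrogen (C9 lies between two quaternary carbons), a silylamide cannot deliver hydride to that ketone, one equivalent of PhSeBr is consumed by the enolate before it can add to the side-chain alkene, peroxide-free NaIO4 avoids epoxidation, and elimination can run only toward C3 since C5 bears no hydrogen, which also merges both C4 epimers.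

Step 13
Reactants: 21 9-oxo enoate diester
Product: 22 (1R,5S,6S,9R)-4,5-bis(hydroxymethyl)-1-methyl-6-[(2R)-6-methylhept-5-en-2-yl]bicyclo[3.3.1]non-3-en-9-ol
Conditions: i-Bu2AlH (8 equiv), CH2Cl2, −78 → 0 °C; aq. potassium sodium tartrate
Reagents that add atoms: none
Why: Aluminium hydride 1,2-reduction takes both esters and the ketone without conjugate reduction of the enoate, and hydride should reach C9 over ring A, where trigonal C4 offers no axial hydrogen, rather than over ring B with its axial H-6 and H-8, so the new hydroxyl comes to lie over ring B (9R) as in the target.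

Step 14
Reactants: 22 triol
Product: 23 (1R,5S,6S,9R)-4,5-bis[(tert-butyldimethylsilyloxy)methyl]-1-methyl-6-[(2R)-6-methylhept-5-en-2-yl]bicyclo[3.3.1]non-3-en-9-ol
Conditions: TBSCl (2.3 equiv), imidazole, DMF, 0 °C → rt
Reagents that add atoms: tert-butyldimethylsilyl chloride, CC(C)(C)[Si](C)(C)Cl
Why: Sterically governed silylation takes the two primary hydroxyls (allylic C11 and neopentyl C12), while the secondary C9 hydroxyl between two quaternary carbons should stay free.

Step 15
Reactants: 23 bis(silyl ether) alcohol
Product: 24 (1R,5S,6S,9R)-4,5-bis[(tert-butyldimethylsilyloxy)methyl]-1-methyl-6-[(2R)-6-methylhept-5-en-2-yl]bicyclo[3.3.1]non-3-en-9-yl acetate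
Conditions: Ac2O, DMAP, Et3N, CH2Cl2, rt → 40 °C
Reagents that add atoms: acetic anhydride, CC(=O)OC(C)=O
Why: DMAP-catalysed acylation can be forced on the hindered but outward-pointing bridge hydroxyl because at this stage the molecule holds only silyl ethers and alkenes, and C9 keeps its configuration since only the O–H bond is engaged.

Step 16
Reactants: 24 bis(silyl ether) acetate
Product: 25 (1R,5S,6S,9R)-4,5-bis(hydroxymethyl)-1-methyl-6-[(2R)-6-methylhept-5-en-2-yl]bicyclo[3.3.1]non-3-en-9-yl acetate
Conditions: HF·pyridine, pyridine, THF, 0 °C → rt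
Reagents that add atoms: none
Why: Fluoride-driven desilylation in a slightly acidic buffered medium removes both silyl groups while avoiding the alkoxide that basic fluoride would create and that would promote acetyl migration from O9 to the C12 hydroxyl, and the crude diol is oxidised at once.

Step 17
Reactants: 25 diol acetate
Product: 26 (1R,5R,6S,9R)-4,5-diformyl-1-methyl-6-[(2R)-6-methylhept-5-en-2-yl]bicyclo[3.3.1]non-3-en-9-yl acetate (target)
Conditions: DMP (3 equiv), pyridine, CH2Cl2, 0 °C → rt
Reagents that add atoms: none
Why: Double Dess–Martin oxidation converts the allylic and the neopentyl primary alcohol into the enal and the bridgehead aldehyde under buffered conditions, and the β-acetoxy aldehyde cannot eliminate or epimerise because C5 bears no hydrogen.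

Compound list
1 | tiglic aldehyde, (E)-2-methylbut-2-enal | C/C=C(\C)C=O | starting material
2 | (1E)-2-methyl-1-(trimethylsilyloxy)buta-1,3-diene | C=C/C(C)=C/O[Si](C)(C)C | intermediate
3 | dimethyl fumarate | COC(=O)/C=C/C(=O)OC | starting material
4 | dimethyl 4-methyl-3-(trimethylsilyloxy)cyclohex-4-ene-1,2-dicarboxylate (racemic, esters trans, epimers at the silyloxy carbon; not isolated) | COC(=O)C1CC=C(C)C(O[Si](C)(C)C)C1C(=O)OC | intermediate
5 | dimethyl 3-hydroxy-4-methylcyclohex-4-ene-1,2-dicarboxylate (racemic, esters trans, carbinol epimers) | COC(=O)C1CC=C(C)C(O)C1C(=O)OC | intermediate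
6 | dimethyl 3-hydroxy-4-methylcyclohexane-1,2-dicarboxylate (racemic diastereomer mixture) | COC(=O)C1CCC(C)C(O)C1C(=O)OC | intermediate
7 | dimethyl 4-methyl-3-oxocyclohexane-1,2-dicarboxylate (racemic diastereomer mixture) | COC(=O)C1CCC(C)C(=O)C1C(=O)OC | intermediate
8 | (R)-citronellal | O=CC[C@H](C)CCC=C(C)C | starting material
9 | (3R)-2-(anilinooxy)-3,7-dimethyloct-6-enal (C2 immaterial; not isolated) | O=CC(ONc1ccccc1)[C@H](C)CCC=C(C)C | intermediate
10 | (3R)-2-(anilinooxy)-3,7-dimethyloct-6-en-1-ol (C2 immaterial) | OCC(ONc1ccccc1)[C@H](C)CCC=C(C)C | intermediate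
11 | (3R)-3,7-dimethyloct-6-ene-1,2-diol (C2 immaterial) | OCC(O)[C@H](C)CCC=C(C)C | intermediate
12 | (2R)-2,6-dimethylhept-5-enal | O=C[C@H](C)CCC=C(C)C | intermediate
13 | (triphenylphosphoranylidene)acetaldehyde | O=CC=P(c1ccccc1)(c1ccccc1)c1ccccc1 | starting material
14 | (2E,4R)-4,8-dimethylnona-2,7-dienal | O=C/C=C/[C@H](C)CCC=C(C)C | intermediate
15 | dimethyl (2R)-2-[(3S,4R)-4,8-dimethyl-1-oxonon-7-en-3-yl]-4-methyl-3-oxocyclohexane-1,2-dicarboxylate (ring C1 and C4 open; not isolated) | O=C1C(C)CCC(C(=O)OC)[C@]1(C(=O)OC)[C@H]([C@H](C)CCC=C(C)C)CC=O | intermediate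
16 | dimethyl (1S,5R,6S)-8-hydroxy-1-methyl-6-[(2R)-6-methylhept-5-en-2-yl]-9-oxobicyclo[3.3.1]nonane-4,5-dicarboxylate (C4 and C8 open; side chain equatorial on ring B) | O=C1[C@@]2(C)CCC(C(=O)OC)[C@]1(C(=O)OC)[C@H]([C@H](C)CCC=C(C)C)CC2O | intermediate
17 | dimethyl (1S,5R,6S)-1-methyl-6-[(2R)-6-methylhept-5-en-2-yl]-9-oxo-8-(phenoxycarbonothioyloxy)bicyclo[3.3.1]nonane-4,5-dicarboxylate (C4 and C8 open) | O=C1[C@@]2(C)CCC(C(=O)OC)[C@]1(C(=O)OC)[C@H]([C@H](C)CCC=C(C)C)CC2OC(=S)Oc1ccccc1 | intermediate
18 | dimethyl (1R,5R,6S)-1-methyl-6-[(2R)-6-methylhept-5-en-2-yl]-9-oxobicyclo[3.3.1]nonane-4,5-dicarboxylate (C4 open) | O=C1[C@@]2(C)CCC(C(=O)OC)[C@]1(C(=O)OC)[C@H]([C@H](C)CCC=C(C)C)CC2 | intermediate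
19 | dimethyl (1R,5R,6S)-1-methyl-6-[(2R)-6-methylhept-5-en-2-yl]-9-oxo-4-(phenylselanyl)bicyclo[3.3.1]nonane-4,5-dicarboxylate (C4 open; not isolated) | O=C1[C@@]2(C)CCC([Se]c3ccccc3)(C(=O)OC)[C@]1(C(=O)OC)[C@H]([C@H](C)CCC=C(C)C)CC2 | intermediate
20 | dimethyl (1R,5R,6S)-1-methyl-6-[(2R)-6-methylhept-5-en-2-yl]-9-oxo-4-(phenylseleninyl)bicyclo[3.3.1]nonane-4,5-dicarboxylate (C4 and Se open; not isolated) | O=C1[C@@]2(C)CCC([Se](=O)c3ccccc3)(C(=O)OC)[C@]1(C(=O)OC)[C@H]([C@H](C)CCC=C(C)C)CC2 | intermediate
21 | dimethyl (1R,5R,6S)-1-methyl-6-[(2R)-6-methylhept-5-en-2-yl]-9-oxobicyclo[3.3.1]non-3-ene-4,5-dicarboxylate | O=C1[C@@]2(C)CC=C(C(=O)OC)[C@]1(C(=O)OC)[C@H]([C@H](C)CCC=C(C)C)CC2 | intermediate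
22 | (1R,5S,6S,9R)-4,5-bis(hydroxymethyl)-1-methyl-6-[(2R)-6-methylhept-5-en-2-yl]bicyclo[3.3.1]non-3-en-9-ol (9-OH over ring B) | O[C@@H]1[C@@]2(C)CC=C(CO)[C@]1(CO)[C@H]([C@H](C)CCC=C(C)C)CC2 | intermediate
23 | (1R,5S,6S,9R)-4,5-bis[(tert-butyldimethylsilyloxy)methyl]-1-methyl-6-[(2R)-6-methylhept-5-en-2-yl]bicyclo[3.3.1]non-3-en-9-ol | O[C@@H]1[C@@]2(C)CC=C(CO[Si](C)(C)C(C)(C)C)[C@]1(CO[Si](C)(C)C(C)(C)C)[C@H]([C@H](C)CCC=C(C)C)CC2 | intermediate
24 | (1R,5S,6S,9R)-4,5-bis[(tert-butyldimethylsilyloxy)methyl]-1-methyl-6-[(2R)-6-methylhept-5-en-2-yl]bicyclo[3.3.1]non-3-en-9-yl acetate | CC(=O)O[C@@H]1[C@@]2(C)CC=C(CO[Si](C)(C)C(C)(C)C)[C@]1(CO[Si](C)(C)C(C)(C)C)[C@H]([C@H](C)CCC=C(C)C)CC2 | intermediate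
25 | (1R,5S,6S,9R)-4,5-bis(hydroxymethyl)-1-methyl-6-[(2R)-6-methylhept-5-en-2-yl]bicyclo[3.3.1]non-3-en-9-yl acetate | CC(=O)O[C@@H]1[C@@]2(C)CC=C(CO)[C@]1(CO)[C@H]([C@H](C)CCC=C(C)C)CC2 | intermediate
26 | (1R,5R,6S,9R)-4,5-diformyl-1-methyl-6-[(2R)-6-methylhept-5-en-2-yl]bicyclo[3.3.1]non-3-en-9-yl acetate | CC(=O)O[C@@H]1[C@@]2(C)CC=C(C=O)[C@]1(C=O)[C@H]([C@H](C)CCC=C(C)C)CC2 | target

Total step count: 17. Longest linear sequence: 13 steps (steps 1–4, then 9–17; the enal branch, steps 5–8, is of equal length).

Steps most likely to fail

Step 9. Four things may go wrong: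
- slow conjugate addition at the crowded C5/C6 junction;
- loss of C1′ integrity through iminium–dienamine equilibration;
- base-induced retro-Michael cleavage during the aldol stage, with erosion of C6;
- an aldol equilibrium that does not favour closure onto the methyl-bearing C1.

The fallback sets out from 7 and 14 and comes back at 18. It makes the two bonds separately, the second one irreversibly. A 6′-hydroxy cinchona alkaloid ether (a bifunctional tertiary amine and hydrogen-bond donor; CH2Cl2, −20 °C) joins 7 and 14 by general-base catalysis. The pseudoenantiomer is chosen to match the (S) sense at C6. This is a known way to add cyclic β-keto esters to β-substituted enals, it involves neither iminium ion nor dienamine, and 15 is isolated. Aldehyde-selective reduction (NaBH4, MeOH/CH2Cl2, −78 °C) gives the hydroxy keto diester F1. An Appel reaction (I2, PPh3, imidazole, CH2Cl2) then gives the iodo keto diester F2. KOt-Bu in THF at 0 °C closes C1–C8 by 6-(enolendo)-exo-tet alkylation of the only ketone enolate. With no aldehyde left, retro-Michael cleavage has no pathway, and steps 10 and 11 fall away.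

Step 12. Three things may go wrong:
- incomplete deprotonation of the hindered C4–H;
- reluctance of the enolate to accept selenium at a carbon next to quaternary C5;
- attack of electrophilic selenium species on the side-chain alkene.

The fallback sets out from 18 and comes back at 21. LiN(i-Pr)2 in the presence of Me3SiCl (internal quench, THF, −78 °C) traps the enolate on oxygen as the ketene silyl acetal F3. Pd(OAc)2 in MeCN at rt then effects a Saegusa–Ito-type dehydrosilylation. The new substituent goes onto oxygen instead of onto C4, β-hydride elimination can involve only C3, and no selenium reagent or oxidant meets the side-chain alkene.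

Step 13. What may go wrong is poor facial selectivity of hydride delivery to C9. The fallback sets out from 23 carried as a C9 epimer mixture through step 14, and comes back at 23. It uncouples the stereo-defining ketone reduction from the ester reduction. The mixture is oxidised (DMP, CH2Cl2, rt) to the bis(silyl ether) ketone F4. This ketone no longer holds an enoate, so the very bulky LiBH(s-Bu)3 (THF, −78 °C) can be used to enforce attack over the less encumbered ring A face. That reagent is ruled out on 21 by its tendency to conjugate reduction.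

Further compounds
F1 | step 9 | hydroxy keto diester, dimethyl (2R)-2-[(3S,4R)-1-hydroxy-4,8-dimethylnon-7-en-3-yl]-4-methyl-3-oxocyclohexane-1,2-dicarboxylate | O=C1C(C)CCC(C(=O)OC)[C@]1(C(=O)OC)[C@H]([C@H](C)CCC=C(C)C)CCO
F2 | step 9 | iodo keto diester, dimethyl (2R)-2-[(3S,4R)-1-iodo-4,8-dimethylnon-7-en-3-yl]-4-methyl-3-oxocyclohexane-1,2-dicarboxylate | O=C1C(C)CCC(C(=O)OC)[C@]1(C(=O)OC)[C@H]([C@H](C)CCC=C(C)C)CCI
F3 | step 12 | ketene silyl acetal, methyl (1R,5R,6S)-4-[methoxy(trimethylsilyloxy)methylidene]-1-methyl-6-[(2R)-6-methylhept-5-en-2-yl]-9-oxobicyclo[3.3.1]nonane-5-carboxylate | O=C1[C@@]2(C)CCC(=C(OC)O[Si](C)(C)C)[C@]1(C(=O)OC)[C@H]([C@H](C)CCC=C(C)C)CC2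
F4 | step 13 | bis(silyl ether) ketone, (1R,5S,6S)-4,5-bis[(tert-butyldimethylsilyloxy)methyl]-1-methyl-6-[(2R)-6-methylhept-5-en-2-yl]bicyclo[3.3.1]non-3-en-9-one | O=C1[C@@]2(C)CC=C(CO[Si](C)(C)C(C)(C)C)[C@]1(CO[Si](C)(C)C(C)(C)C)[C@H]([C@H](C)CCC=C(C)C)CC2
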